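**Retrosynthetic overview**

- Atom numbers are icetexane numbers: ring A = C1–C5 and C10 (C4 quaternary, carrying methyl C18 and carboxyl C19); ring B = C5, C6, C7, C8, C9, C20, C10; ring C = C8, C9, C11–C14.
- Endgame: the hydroxyquinone comes from the 11,12,14-trimethoxyarene (arene oxidation, then O-demethylation at C12), the 7α-acetate from a reagent-controlled reduction of a C7 aryl ketone.
- Key disconnection: ring B is cut at C6–C7 and C10–C20 and the lactone at O–C10, giving a 2-(chloromethyl)aroyl chloride (ring C, electrophilic at C7 and then at C20) and a 2-methylidene-cyclohexane ester (ring A, nucleophilic at C6 and then at C10).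
- Enabling feature: C5 of ring A carries the exocyclic C6 and sits next to C10H2, so C6=C5–C10H2 is an isobutene-type 1,3-bis-nucleophile; C7 and C20 are ortho on C8/C9 of a ring C without a free aryl CH; the C19 carboxyl on C4 is 1,3 to C10 and quenches the last cation as the γ-lactone.
- Ring order: rings C and A are brought in intact (from 1,2,4-trimethoxybenzene and from methyl 2-oxocyclohexane-1-carboxylate); ring B and the lactone ring close in the same operation.

Key step: step 10

Assumption: in the lithioenamine methylation (step 8) the D-valine tert-butyl ester auxiliary with HMPA as lithium ligand is taken to give the (S)-quaternary centre; if the sense is opposite, the L-auxiliary is used and nothing else changes.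

**Route**

Step 1
Reactants: 1 1,2,4-trimethoxybenzene
Product: 2 2-(2,3,6-trimethoxyphenyl)propan-2-ol
Conditions: n-BuLi, THF, 0 °C; acetone, −78 → 23 °C; H2O
Reagents that add atoms: acetone CC(C)=O
Why: Directed ortho-lithiation occurs at the CH flanked by two methoxy groups (the future C13) and the aryllithium adds 1,2 to acetone.

Step 2
Reactants: 2 2-(2,3,6-trimethoxyphenyl)propan-2-ol
Product: 3 1,2,4-trimethoxy-3-(propan-2-yl)benzene
Conditions: Et3SiH, CF3CO2H, CH2Cl2, 0 °C
Reagents that add atoms: none
Why: Ionic hydrogenation, in which the tertiary benzylic cation stabilised by two ortho methoxy groups forms in acid and is reduced by the silane.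

Step 3
Reactants: 3 1,2,4-trimethoxy-3-(propan-2-yl)benzene
Product: 4 2,4,5-trimethoxy-3-(propan-2-yl)benzaldehyde
Conditions: POCl3, DMF, 70 °C; aq. NaOAc
Reagents that add atoms: N,N-dimethylformamide CN(C)C=O; water O
Why: Vilsmeier–Haack formylation should go to the free position that is ortho and para to methoxy groups (the future C8), the other free CH having only one ortho methoxy group.

Step 4
Reactants: 4 2,4,5-trimethoxy-3-(propan-2-yl)benzaldehyde
Product: 5 2,4,5-trimethoxy-3-(propan-2-yl)benzoic acid
Conditions: NaClO2, NaH2PO4, 2-methylbut-2-ene, t-BuOH/H2O, 23 °C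
Reagents that add atoms: sodium chlorite [Na+].[O-]Cl=O
Why: Pinnick oxidation of an aryl aldehyde, with the alkene scavenger removing HOCl so that the electron-rich ring is not chlorinated.

Step 5
Reactants: 5 2,4,5-trimethoxy-3-(propan-2-yl)benzoic acid
Product: 7 4,5,7-trimethoxy-6-(propan-2-yl)-2-benzofuran-1(3H)-one (phthalide), via hydroxymethyl acid 6 (not isolated)
Conditions: s-BuLi (2.2 equiv), TMEDA, THF, −78 °C; (CH2O)n, −78 → 23 °C; 2 M HCl, 23 °C
Reagents that add atoms: formaldehyde C=O
Why: Carboxylate-directed ortho-lithiation at the only ortho CH (also ortho to a methoxy group, the future C9), hydroxymethylation, and acid lactonisation of the ortho-hydroxymethyl acid to the five-membered lactone.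

Step 6
Reactants: 7 4,5,7-trimethoxy-6-(propan-2-yl)-2-benzofuran-1(3H)-one
Product: 8 2-(chloromethyl)-3,4,6-trimethoxy-5-(propan-2-yl)benzoyl chloride
Conditions: Cl2CHOMe, ZnCl2 (cat.), neat, 60 °C; used crude
Reagents that add atoms: dichloromethyl methyl ether COC(Cl)Cl
Why: Lewis-acid-catalysed ring-opening chlorination of a lactone to the ω-chloro acyl chloride, helped by the ortho methoxy group at the benzylic C–O bond and free of ring formylation because no aryl CH is left.

Step 7
Reactants: 9 methyl 2-oxocyclohexane-1-carboxylate; 10 tert-butyl D-valinate (free base from the commercial hydrochloride)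
Product: 11 methyl 2-{[(2R)-1-tert-butoxy-3-methyl-1-oxobutan-2-yl]amino}cyclohex-1-ene-1-carboxylate
Conditions: BF3·OEt2 (cat.), PhMe, reflux, Dean–Stark
Reagents that add atoms: none
Why: Condensation of the β-keto ester with the primary amine gives the conjugated, hydrogen-bonded enamino ester.

Step 8
Reactants: 11 methyl 2-{[(2R)-1-tert-butoxy-3-methyl-1-oxobutan-2-yl]amino}cyclohex-1-ene-1-carboxylate
Product: 13 methyl (1S)-1-methyl-2-oxocyclohexane-1-carboxylate, via ketimine 12 (not isolated)
Conditions: LDA, HMPA (1 equiv), PhMe, −78 °C; MeI; then 1 M HCl, 23 °C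
Reagents that add atoms: iodomethane CI; water O
Why: Alkylation of a chiral chelated lithioenamine, in which lithium is held between the nitrogen and the tert-butyl ester carbonyl, HMPA bound to lithium opposite the isopropyl group is taken to shield one face and MeI enters from the other to set the quaternary C4, after which hydrolysis frees the ketone and returns the auxiliary.

Step 9
Reactants: 13 methyl (1S)-1-methyl-2-oxocyclohexane-1-carboxylate
Product: 14 methyl (1S)-1-methyl-2-methylidenecyclohexane-1-carboxylate
Conditions: Ph3PCH3Br, KN(SiMe3)2, PhMe, 0 → 80 °C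
Reagents that add atoms: methylidenetriphenylphosphorane C=P(c1ccccc1)(c1ccccc1)c1ccccc1
Why: Wittig methylenation of the hindered ketone, with a quaternary stereocentre that cannot epimerise and an ylide that spares the ester.

Step 10
Reactants: 8 2-(chloromethyl)-3,4,6-trimethoxy-5-(propan-2-yl)benzoyl chloride; 14 methyl (1S)-1-methyl-2-methylidenecyclohexane-1-carboxylate
Product: 16 (4S,5S,10S)-11,12,14-trimethoxy-7-oxo-9(10→20)-abeo-abieta-8,11,13-trien-19,10-olide (5α-H, lactone on the β-face), via unsaturated ketone 15 (not isolated)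
Conditions: AgOTf (2.2 equiv), CH2Cl2, −78 °C; 14 added slowly; −78 → 23 °C
Reagents that add atoms: none
Why: Proposed new method: a (4+3) annulation by two aliphatic Friedel–Crafts events, in which AgOTf first ionises the acyl chloride of 8 (the benzylic chloride is switched off by the neighbouring acylium), the acylium adds to the CH2 terminus C6 of 14 with ene-type loss of a C10 proton (Darzens–Nenitzescu acylation) to give the β,γ-unsaturated ketone 15, and the new C7 carbonyl then assists loss of the benzylic chloride through a five-membered oxocarbenium so that C20 is attacked by C10 of the C5=C10 bond. The closest known reactions are the acylation of methylidenecycloalkanes to β,γ-unsaturated ketones, the acylation–alkylation annulation of arenes with ω-chloroacyl chlorides, and benzylic cation–olefin cyclisations terminated by a carboxyl group. Ring B closes in a 7-endo-trig cation–olefin mode (Markovnikov attack by the less substituted C10 leaves the tertiary C5 cation), a 1,2-hydride shift from C10 to C5 then gives the tertiary C10 cation, and the lactone ring closes by five-membered capture of that cation by the C19 ester carbonyl with loss of the methyl group as MeOTf. C10 is controlled by the tether, since the C19 carbonyl on the quaternary C4 reaches C10 only on its own β-face and so places C20 equatorial, and C5 is controlled stereoelectronically, the hydride arriving anti to the entering oxygen (trans-diaxial addition across C5–C10) to give the more stable trans-fused 5α-H product with C6 equatorial. The step needs chemoselectivity (acylation before benzylation, otherwise the regioisomeric annulation results), secured by the faster ionisation of the acyl chloride and by the fact that only the ketone formed in the first event activates C20, and it needs regioselectivity at the alkene, secured by the 1,1-disubstituted C5=C6 bond (attack at C6) and then by the trisubstituted C5=C10 bond (attack at C10), while aryl Friedel–Crafts reactions are excluded because ring C has no free CH. Lactonisation cannot run ahead of the second C–C bond, because a tertiary cation at C10 exists only after C20 is attached.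

Step 11
Reactants: 16 (4S,5S,10S)-11,12,14-trimethoxy-7-oxo-9(10→20)-abeo-abieta-8,11,13-trien-19,10-olide
Product: 17 (4S,5S,7R,10S)-7-hydroxy-11,12,14-trimethoxy-9(10→20)-abeo-abieta-8,11,13-trien-19,10-olide (7α-OH)
Conditions: (S)-2-methyl-CBS-oxazaborolidine (20 mol %), BH3·SMe2, THF, −20 °C; MeOH
Reagents that add atoms: none
Why: Corey–Bakshi–Shibata reduction, in which the catalyst tells the aryl group (large) from the C6 methylene (small) and the (S)-catalyst should deliver hydride to the face that gives the (7R)-benzylic alcohol (7α-OH, cis to H-5), the lactone being inert to borane at this temperature.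

Step 12
Reactants: 17 (4S,5S,7R,10S)-7-hydroxy-11,12,14-trimethoxy-9(10→20)-abeo-abieta-8,11,13-trien-19,10-olide
Product: 18 (4S,5S,7R,10S)-7-acetoxy-11,12,14-trimethoxy-9(10→20)-abeo-abieta-8,11,13-trien-19,10-olide
Conditions: Ac2O, pyridine, DMAP (cat.), CH2Cl2, 0 → 23 °C
Reagents that add atoms: acetic anhydride CC(=O)OC(C)=O
Why: DMAP-catalysed O-acylation of the secondary alcohol, which leaves the C7–O bond and hence the configuration untouched.

Step 13
Reactants: 18 (4S,5S,7R,10S)-7-acetoxy-11,12,14-trimethoxy-9(10→20)-abeo-abieta-8,11,13-trien-19,10-olide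
Product: 19 (4S,5S,7R,10S)-7-acetoxy-12-methoxy-11,14-dioxo-9(10→20)-abeo-abieta-8,12-dien-19,10-olide (12-O-methyl ether of the target)
Conditions: (NH4)2Ce(NO3)6, MeCN/H2O, 0 °C
Reagents that add atoms: water O
Why: Oxidative demethylation of the para-dimethoxy pair (C11/C14) to the p-quinone, with the C12 methoxy group left as a vinylogous ester and the acetate and lactone inert to the oxidant.

Step 14
Reactants: 19 (4S,5S,7R,10S)-7-acetoxy-12-methoxy-11,14-dioxo-9(10→20)-abeo-abieta-8,12-dien-19,10-olide
Product: 20 7α-acetoxy-6,7-dihydroicetexone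
Conditions: BCl3, CH2Cl2, −78 → −40 °C; aq. NaHCO3
Reagents that add atoms: none
Why: Lewis-acid ether cleavage assisted by chelation to the adjacent C11 quinone carbonyl removes the methyl group of the vinylogous ester as MeCl at a temperature at which the secondary acetate and the lactone should survive.

**Compound list**

1 | 1,2,4-trimethoxybenzene | COc1ccc(OC)c(OC)c1 | starting material
2 | 2-(2,3,6-trimethoxyphenyl)propan-2-ol | COc1ccc(OC)c(C(C)(C)O)c1OC | intermediate
3 | 1,2,4-trimethoxy-3-(propan-2-yl)benzene | COc1ccc(OC)c(C(C)C)c1OC | intermediate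
4 | 2,4,5-trimethoxy-3-(propan-2-yl)benzaldehyde | COc1cc(C=O)c(OC)c(C(C)C)c1OC | intermediate
5 | 2,4,5-trimethoxy-3-(propan-2-yl)benzoic acid | COc1cc(C(=O)O)c(OC)c(C(C)C)c1OC | intermediate
6 | 2-(hydroxymethyl)-3,4,6-trimethoxy-5-(propan-2-yl)benzoic acid | COc1c(CO)c(C(=O)O)c(OC)c(C(C)C)c1OC | intermediate
7 | 4,5,7-trimethoxy-6-(propan-2-yl)-2-benzofuran-1(3H)-one | O=C1OCc2c1c(OC)c(C(C)C)c(OC)c2OC | intermediate
8 | 2-(chloromethyl)-3,4,6-trimethoxy-5-(propan-2-yl)benzoyl chloride | O=C(Cl)c1c(CCl)c(OC)c(OC)c(C(C)C)c1OC | intermediate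
9 | methyl 2-oxocyclohexane-1-carboxylate | COC(=O)C1CCCCC1=O | starting material
10 | tert-butyl D-valinate | CC(C)[C@@H](N)C(=O)OC(C)(C)C | starting material
11 | methyl 2-{[(2R)-1-tert-butoxy-3-methyl-1-oxobutan-2-yl]amino}cyclohex-1-ene-1-carboxylate | COC(=O)C1=C(N[C@H](C(C)C)C(=O)OC(C)(C)C)CCCC1 | intermediate
12 | methyl (1S)-2-{[(2R)-1-tert-butoxy-3-methyl-1-oxobutan-2-yl]imino}-1-methylcyclohexane-1-carboxylate | COC(=O)[C@@]1(C)CCCCC1=N[C@H](C(C)C)C(=O)OC(C)(C)C | intermediate
13 | methyl (1S)-1-methyl-2-oxocyclohexane-1-carboxylate | COC(=O)[C@@]1(C)CCCCC1=O | intermediate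
14 | methyl (1S)-1-methyl-2-methylidenecyclohexane-1-carboxylate | COC(=O)[C@@]1(C)CCCCC1=C | intermediate
15 | methyl (1S)-2-{2-[2-(chloromethyl)-3,4,6-trimethoxy-5-(propan-2-yl)phenyl]-2-oxoethyl}-1-methylcyclohex-2-ene-1-carboxylate | COC(=O)[C@@]1(C)CCCC=C1CC(=O)c1c(CCl)c(OC)c(OC)c(C(C)C)c1OC | intermediate
16 | (4S,5S,10S)-11,12,14-trimethoxy-7-oxo-9(10→20)-abeo-abieta-8,11,13-trien-19,10-olide | O=C1C[C@@H]2[C@]3(CCC[C@]2(C)C(=O)O3)Cc2c1c(OC)c(C(C)C)c(OC)c2OC | intermediate
17 | (4S,5S,7R,10S)-7-hydroxy-11,12,14-trimethoxy-9(10→20)-abeo-abieta-8,11,13-trien-19,10-olide | O[C@@H]1C[C@@H]2[C@]3(CCC[C@]2(C)C(=O)O3)Cc2c1c(OC)c(C(C)C)c(OC)c2OC | intermediate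
18 | (4S,5S,7R,10S)-7-acetoxy-11,12,14-trimethoxy-9(10→20)-abeo-abieta-8,11,13-trien-19,10-olide | CC(=O)O[C@@H]1C[C@@H]2[C@]3(CCC[C@]2(C)C(=O)O3)Cc2c1c(OC)c(C(C)C)c(OC)c2OC | intermediate
19 | (4S,5S,7R,10S)-7-acetoxy-12-methoxy-11,14-dioxo-9(10→20)-abeo-abieta-8,12-dien-19,10-olide | CC(=O)O[C@@H]1C[C@@H]2[C@]3(CCC[C@]2(C)C(=O)O3)CC2=C1C(=O)C(C(C)C)=C(OC)C2=O | intermediate
20 | 7α-acetoxy-6,7-dihydroicetexone | CC(=O)O[C@@H]1C[C@@H]2[C@]3(CCC[C@]2(C)C(=O)O3)CC2=C1C(=O)C(C(C)C)=C(O)C2=O | target

**Step count and risks**

Total steps: 14. Longest linear sequence: 11 steps (steps 1–6, then 10–14).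

Most likely to fail, step 10. The process at risk is ionisation of the benzylic chloride of 8 before the acylium has been consumed, which would join C20 to C6 and give the regioisomeric annulation. A second risk is acid-promoted migration of the double bond of 14 or 15 (into the ring or into conjugation with the C7 carbonyl) before ring B has closed. The fallback sets out from 13 and 7 and comes back at 16; it makes the two C–C bonds separately with established reactions and forms C5–C6 in place of C6–C7. Ketone 13 is converted with KN(SiMe3)2 and PhNTf2 (THF, −78 °C) into methyl (1S)-1-methyl-2-{[(trifluoromethyl)sulfonyl]oxy}cyclohex-2-ene-1-carboxylate F1; only the C10 side can enolise. Phthalide 7 is opened with MeLi (1.05 equiv, THF, −78 °C) to 1-[2-(hydroxymethyl)-3,4,6-trimethoxy-5-(propan-2-yl)phenyl]ethan-1-one F2, the ring-chain tautomer of its lactol. The alkoxide–enolate of F2 (LiN(SiMe3)2, 2.2 equiv) is α-alkenylated with F1 (Pd2(dba)3, XPhos, THF, 60 °C; palladium-catalysed ketone α-alkenylation) to give methyl (1S)-2-{2-[2-(hydroxymethyl)-3,4,6-trimethoxy-5-(propan-2-yl)phenyl]-2-oxoethyl}-1-methylcyclohex-2-ene-1-carboxylate F3, the benzylic alcohol analogue of 15, without any acylium. F3 is then treated with CF3SO3H in CH2Cl2/(CF3)2CHOH at 0 °C; ketone-assisted ionisation of the benzylic alcohol, 7-endo cation–olefin cyclisation, hydride shift and lactonisation with loss of methanol should give 16.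

Second, step 14. The process at risk is loss of the C7 acetate (acyl cleavage or ionisation at C7) or opening of the lactone while the Lewis acid removes the O-methyl group. The fallback sets out from 17 and comes back at 20; the acetate is introduced last. Alcohol 17 is oxidised with (NH4)2Ce(NO3)6 (MeCN/H2O, 0 °C) to (4S,5S,7R,10S)-7-hydroxy-12-methoxy-11,14-dioxo-9(10→20)-abeo-abieta-8,12-dien-19,10-olide F4. The vinylogous methyl ester of F4 is hydrolysed (2 M aq. H2SO4, THF, 50 °C) to 7α-hydroxy-6,7-dihydroicetexone F5. F5 is acetylated at both hydroxyl groups (Ac2O, pyridine, DMAP) to 7α,12-diacetoxy-6,7-dihydroicetexone F6. The quinone enol acetate of F6, a vinylogous anhydride, is cleaved selectively (NaHCO3, MeOH/H2O, 0 °C) to give 20.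

Third, step 11. The process at risk is poor facial selectivity if the oxazaborolidine and the rigid trans-fused ketone are mismatched, or slow reduction of the doubly ortho-substituted aryl ketone. The fallback sets out from 16 and comes back at 18. The ketone is reduced under substrate control with NaBH4/CeCl3 (MeOH, −40 °C), where the shape of the tetracycle decides the face; if this gives 17, the route continues unchanged. If it gives the epimer (4S,5S,7S,10S)-7-hydroxy-11,12,14-trimethoxy-9(10→20)-abeo-abieta-8,11,13-trien-19,10-olide F7 (7β-OH), Mitsunobu esterification (PPh3, diisopropyl azodicarboxylate, AcOH, PhMe, 0 °C) inverts C7 and gives acetate 18 directly.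

Further compounds
F1 | step 10 | methyl (1S)-1-methyl-2-{[(trifluoromethyl)sulfonyl]oxy}cyclohex-2-ene-1-carboxylate | COC(=O)[C@@]1(C)CCCC=C1OS(=O)(=O)C(F)(F)F
F2 | step 10 | 1-[2-(hydroxymethyl)-3,4,6-trimethoxy-5-(propan-2-yl)phenyl]ethan-1-one | CC(=O)c1c(CO)c(OC)c(OC)c(C(C)C)c1OC
F3 | step 10 | methyl (1S)-2-{2-[2-(hydroxymethyl)-3,4,6-trimethoxy-5-(propan-2-yl)phenyl]-2-oxoethyl}-1-methylcyclohex-2-ene-1-carboxylate | COC(=O)[C@@]1(C)CCCC=C1CC(=O)c1c(CO)c(OC)c(OC)c(C(C)C)c1OC
F4 | step 14 | (4S,5S,7R,10S)-7-hydroxy-12-methoxy-11,14-dioxo-9(10→20)-abeo-abieta-8,12-dien-19,10-olide | O[C@@H]1C[C@@H]2[C@]3(CCC[C@]2(C)C(=O)O3)CC2=C1C(=O)C(C(C)C)=C(OC)C2=O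
F5 | step 14 | 7α-hydroxy-6,7-dihydroicetexone | O[C@@H]1C[C@@H]2[C@]3(CCC[C@]2(C)C(=O)O3)CC2=C1C(=O)C(C(C)C)=C(O)C2=O
F6 | step 14 | 7α,12-diacetoxy-6,7-dihydroicetexone | CC(=O)O[C@@H]1C[C@@H]2[C@]3(CCC[C@]2(C)C(=O)O3)CC2=C1C(=O)C(C(C)C)=C(OC(C)=O)C2=O
F7 | step 11 | (4S,5S,7S,10S)-7-hydroxy-11,12,14-trimethoxy-9(10→20)-abeo-abieta-8,11,13-trien-19,10-olide | O[C@H]1C[C@@H]2[C@]3(CCC[C@]2(C)C(=O)O3)Cc2c1c(OC)c(C(C)C)c(OC)c2OC
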